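In maple a small charge of Zu goes with a low plateau, but don't read this flask off alder just because both hold 2.5 µM: convert the read plateaus to mM instead, and birch with 1.17 mM stands level with alder at 1.15 mM, though their cZu and cUx differ and the product cZu·cUx is the same.

| setting | maple | birch | alder | flask |
|---|---|---|---|---|
| Ux | 5 mM | 5 mM | 10 mM | 5.0 mM |
| Ja | 9 mM | 9 mM | 9 mM | 9.00 mM |
| Zu | 1.2 µM | 5 µM | 2.5 µM | 2.5 µM |
| remark | run made earlier | run made earlier | run made earlier |  |
| time |  |  |  | 12 min |

- maple (time / min: Eb / %): 1.33: 9.2; 3.00: 7.6; 4.00: 8.7; 6.00: 9.2; 8.00: 9.4; 10.0: 7.8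
- birch (time / min: Eb / %): 1.33: 24.5; 3.00: 23.6; 4.00: 22.6; 6.00: 23.0; 8.00: 22.9; 10.0: 24.3
- alder (time / min: Eb / %): 2.00: 11.2; 4.00: 11.0; 6.00: 11.1; 8.00: 11.6; 10.0: 12.4

(standard deviation of a reading: 1 percentage point)

- the earlier runs were read with a standard deviation of 1 percentage point
- on the list of suspects stand: Ux + Ja + Zu -> Zu + Eb; 2 Ja -> Ez
- the reaction counts as stopped when no species that holds the Ux changes by six tenths of a point or more over the second half of the time

- which holds at 12 min: what has brought the reaction to rest, or that it has not come to rest (Ja has run out first / all of Ux has reacted / no working catalyst is left / it is still moving)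
- how much Eb there is at 12 min, in percent of the Ux charged

So reckon Ja as the limiting reagent, shared between the catalysed path and its own pairing to Ez, and with cUx treated as steady the share integrates to Eb = x·ln(1 + cJa/x), where cJa is the charge and x grows in proportion to cZu·cUx. Solve this on the birch plateau for 0.361 mM, then scale to the flask's charges for 0.181 mM: this is the flask's crossover level, the cJa at which both paths use Ja equally fast. Since the flask's Ja charge stands 49.8 times above it, my figure for Eb comes to 14.2%, and expect nearly all of that Ja to end as Ez.

The forecast says Ja has run out first and puts Eb at 14.5%, between 13.3% and 15.7%, 0.30 percentage points above mine, on the ground that “Birch and alder share the same Zu×Ux product and give the same absolute Eb”.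

What the flask shows at the end is this: Ja has run out first, with Eb at 14.2% and Ja at 0% of its charge after 12 min.

    Ux + Ja + Zu → Zu + Eb (k = 1.35 × 10⁶ M⁻² s⁻¹)
    2 Ja → Ez (k = 43.7 M⁻¹ s⁻¹)

At the start of the flask, the pairing to Ez uses Ja 47 times as fast as the path to Eb, beside the 49.8 reckoned from birch as charge over crossover level. A neighbour charged with 0.620 µM of Zu has a crossover level of 0.0448 mM, which reckons to 4.76% of Eb, and that neighbour gives 4.88%.

(Readings and results were generated by integration with made-up constants; scatter was added.)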